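Start with the balance.

    substrate + enzyme ⇌ complex (K1 = 140 L mol⁻¹, k1 = 24000 L mol⁻¹ s⁻¹)
    complex ⇌ enzyme + target (K2 = 0.038 M, k2 = 1300 min⁻¹)
    substrate + target → side product (k3 = 4.7 L mol⁻¹ min⁻¹)

common to all: enzyme 0.0099 mol%

| run | substrate | time | remark |
|---|---|---|---|
| grey | 20 mM (fed, over 2.00 h) | 4.0 h | a stirred flask in which substrate is dosed at a steady rate over 2.00 h without added volume, worked up at 4.0 h |
| violet | 20 mM |  | a single well-mixed tank run continuously and read at steady state, 4.0 h in it on average |
| teal | 20 mM | 4.0 h | a closed flask charged with all of it at once and left for 4.0 h |

- in percentages every species weighs as the substrate in it: one side product counts as two
- the stated concentrations are those of everything mixed, before any reaction; amounts are the same in each set-up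
- the feed brings no volume worth counting
- run time (grey): 4.0 h

* the set-up with the highest share of target in all that became target or side product, at the outlet or at the end ("none" if the first two lie within 2 percentage points) (grey / violet / teal / none)
* share of target in all that became target or side product, at the outlet or at the end, grey
* share of target in all that became target or side product, at the outlet or at the end, violet
* share of target in all that became target or side product, at the outlet or at the end, teal

**The pool.** Steps 1 and 2 together carry substrate to target and back through the enzyme, and at balance [target]/[substrate] is K1 times K2, or 5.32. I treat step 3 as a correction on a rapid pre-equilibrium, an assumption I test below, and follow one thing, the pool [substrate] + [target]. Each step 3 event removes two units of it, at a rate that goes with the pool squared. This gives 39.9 min as the pool time, the time after which the balanced pool has fallen to half of its charge. At any later moment the part left is one over one plus elapsed time divided by pool time.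

**Turned round.** For teal to beat violet, a flask that starts high has to keep a larger share than one held low, and my pool reckoning does not give that, since its loss goes with the pool squared. So I ask how well the pool reckoning fits this flask. At its top rate, with all of it bound and passing through step 2, the enzyme turns over the whole charge in 7.77 min. The pool time is longer by a factor of 5.14, so I expect a second-order loss, which spares a flask running at a low level.

**By hand.** Teal runs through 6.01 pool times and keeps 14.3 % of its pool, which gives a share of 12.3 %. Violet sits at the level where feed balances loss, 33.3 % of the pool, which gives 29.6 %, higher than teal. Grey needs a dosing term, and my hand stops there.

**The forecast.** It names violet, with grey 18 %, violet 28 % and teal 12.6 %, since the loss “hurts most when concentrations stay high for long”. My violet stands above its figure and my teal below.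

**The result.** The best is violet, with grey 18.0 %, violet 27.6 % and teal 12.4 %. Violet holds substrate at 1.16 mM beside target at 26.0 % of the charge, a reading of 4.49 for [target]/[substrate], lower than the balance. In the neighbour flask, teal's recipe with 50 mM of substrate, the pool time shortens to 16.0 min, so 4.0 h is 15.0 pool times and target should stand at 5.26 %; that flask holds 5.28 %.

(The rate constants stand for no real mixture; no experiment stands behind them.)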